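A closed, stirred vessel at constant volume holds the flask in question. It is the north-east run continued, and the north run is an earlier, colder one with more impurity.

| setting | north-east | north | flask |
|---|---|---|---|
| starting material | 20 mM | 20 mM | 20 mM |
| second substrate | 20 mM | 20 mM | 20.0 mM |
| free catalyst | 2 mM | 2 mM | 2.0 mM |
| impurity | 1.7 mM | 2.5 mM | 1.7 mM |
| temperature | 0 °C | −5 °C | 0 °C |
| remark | the very flask that is asked about, followed so far | run made earlier |  |
| time |  |  | 2.5 h |

| north-east: time / min | north-east: target / % | north: time / min | north: target / % |
|---|---|---|---|
| 8.00 | 4.8 | 10.0 | 0.6 |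
| 15.0 | 5.8 | 30.0 | 1.6 |
| 40.0 | 8.9 | 50.0 | 1.1 |
| 90.0 | 11.1 | 80.0 | 1.8 |

(standard deviation of a reading: 0.5 percentage points)

- alpha: at 2.5 h take out 90% of the target then present, then wait 80 min
- theta: change nothing and wait 80 min more
- gamma: at 2.5 h raise the temperature by 25 K, then wait 80 min
- eta: at 2.5 h add free catalyst, 50.0% of the amount charged, then wait 80 min

- target, in percent of the starting material first charged, at 2.5 h
- the remedy with the largest gain of target, or "none" below 2 percentage points (alpha / theta / gamma / eta / none)
- target present, with what was taken out counted in, in percent of the starting material first charged, after alpha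
- target present, with what was taken out counted in, in percent of the starting material first charged, after theta

- what is taken out of target is counted as made
- additions bring no volume worth counting

Read as a poison that takes free catalyst one for one, the charges set a crossing at c(impurity) = c(free catalyst). In the north run c(impurity) stands above c(free catalyst), and its readings stay at or below 1.8% up to 80.0 min. That run is also colder, so the comparison is not clean.

In the north-east run c(free catalyst) stands above c(impurity), leaving a surplus of 0.300 mM. Its readings rise 3.1 percentage points in the 25.0 min after 15.0 min, but 2.2 points in the 50.0 min after 40.0 min, so the curve slows.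

The last reading is 2.22 mM of target, so the turnover number is 7.40, the amount of target made per amount of surplus catalyst. This is a reading, and it includes target made before the poison finished.

This reckoning therefore puts target at 2.5 h close to 11.1%, and gives alpha, theta and gamma less than 2 points each, since none of them adds to the surplus. Eta adds 1.00 mM, which, provided no impurity stands by then, gives 37 points, well above the margin.

The forecast gives 12.4%, a little above this reckoning, with 14% after alpha and 13.3% after theta, and it names eta: “Fresh catalyst, with the impurity now spent, should restart the reaction, so eta is best.”

The flask gives 11.6%, with 11.6% after alpha and 11.6% after theta. The largest gain is eta, at 37 points, against the 37 points reckoned.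

    free catalyst + impurity → spent catalyst B (k = 6680 L mol⁻¹ min⁻¹, Ea = 46.0 kJ mol⁻¹)
    catalyst intermediate B → free catalyst + second product (k = 2.76 min⁻¹, Ea = 79.0 kJ mol⁻¹)
    catalyst intermediate A → spent catalyst A (k = 0.256 min⁻¹, Ea = 87.0 kJ mol⁻¹)
    starting material + free catalyst ⇌ catalyst intermediate A (K = 40.6 L mol⁻¹, k = 99.4 L mol⁻¹ min⁻¹, Ea = 42.0 kJ mol⁻¹, ΔH = −66.0 kJ mol⁻¹)
    second substrate + free catalyst ⇌ catalyst intermediate B (K = 79.4 L mol⁻¹, k = 857 L mol⁻¹ min⁻¹, Ea = 51.0 kJ mol⁻¹, ΔH = −27.0 kJ mol⁻¹)
    catalyst intermediate A → free catalyst + target (k = 1.98 min⁻¹, Ea = 75.0 kJ mol⁻¹)
    (constants at 0 °C)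

At 150 min this flask holds spent catalyst B at 85.0% and spent catalyst A at 15.0% of the catalyst charged, the latter being 0.300 mM, the size of the surplus. The forecast would fail on a flask with c(impurity) at 1.83 mM or c(free catalyst) at 1.87 mM, other amounts held, where "now" has moved by 5 points. The neighbour flask charges 12 mM of starting material with the same surplus, so a turnover number of 7.40 gives 18.5% of its smaller charge, and that flask stands at 19.1% at 2.5 h.

Readings and results were generated by integration from invented constants; scatter was added.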